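# Total synthesis of CNP0000262.1, (2S)-8-[2-(2-hydroxy-4,6-dimethoxy-5-methylphenyl)ethyl]-5,7-dimethoxyflavan

## Retrosynthetic overview
1. The free-phenol bibenzyl arm is unmasked last from a 2-arylbenzofuran by two hydride transfers. The phenol therefore never needs a protecting group.
2. The benzofuran–flavan is cut at three bonds at once, all made in one flask. These are C4–C4a of pyran ring C (aryllithium plus primary chloride) and the aryl–alkyne and O–C bonds of the furan ring (alkyne plus o-iodophenol).
3. The open precursor is an (S)-benzylic aryl ether. It comes from Mitsunobu inversion of bought (R)-3-chloro-1-phenylpropan-1-ol with an iodosalicylaldehyde, followed by CHO → C≡CH.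
4. The iodophenol partner comes from 2,6-dimethoxytoluene by C–H borylation/oxidation and ortho-iodination.
5. Ring order: aromatic rings A, B (phenyl) and D are bought. Ring C and then the furan ring form in the same operation, and the furan ring is opened in the last step.

Assumption: mono-iodination of 5 takes place at C3 (ortho to the free OH), as it does for the corresponding acetophenone, and 7 is bought enantiopure.

## Route

Step 1
Reactants: 1 2,6-dimethoxytoluene
Product: 3 3,5-dimethoxy-4-methylphenol, via aryl pinacol boronate 2 (not isolated)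
Conditions: [Ir(OMe)(cod)]2 (1 mol %), 4,4'-di-tert-butyl-2,2'-bipyridine (2 mol %), B2pin2 (0.6 equiv), THF, 80 °C; then Oxone (2KHSO5·KHSO4·K2SO4), acetone/H2O, rt, 10 min, same flask
Reagents that add atoms: bis(pinacolato)diboron, CC1(C)OB(OC1(C)C)B1OC(C)(C)C(C)(C)O1 (boron group of 2); potassium peroxymonosulfate from Oxone, [K+].[O-]S(=O)(=O)OO (phenol oxygen of 3)
Why: Sterically governed iridium-catalysed aromatic C–H borylation (Hartwig–Miyaura type) reaches only the C–H para to the methyl group, because the other two C–H bonds sit next to OMe, and the boronate is oxidised in place (one-pot C–H borylation/oxidation to a phenol).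

Step 2
Reactants: 3 3,5-dimethoxy-4-methylphenol
Product: 4 2-iodo-3,5-dimethoxy-4-methylphenol
Conditions: NIS (1.0 equiv), MeCN, −20 → 0 °C, dark
Reagents that add atoms: N-iodosuccinimide, O=C1CCC(=O)N1I
Why: Electrophilic aromatic iodination; the para position is blocked by methyl and the two open ortho positions are equivalent, so one equivalent of NIS can give only this mono-iodide.

Step 3
Reactants: 5 2-hydroxy-4,6-dimethoxybenzaldehyde
Product: 6 2-hydroxy-3-iodo-4,6-dimethoxybenzaldehyde
Conditions: NIS (1.05 equiv), CF3CO2H (10 mol %), MeCN, 0 °C → rt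
Reagents that add atoms: N-iodosuccinimide, O=C1CCC(=O)N1I
Why: Electrophilic aromatic iodination directed ortho to the free phenol, so iodine goes to C3 rather than to the more crowded C5 between two OMe groups, and this carbon later becomes C4a.

Step 4
Reactants: 6 2-hydroxy-3-iodo-4,6-dimethoxybenzaldehyde, 7 (1R)-3-chloro-1-phenylpropan-1-ol
Product: 8 2-[(1S)-3-chloro-1-phenylpropoxy]-3-iodo-4,6-dimethoxybenzaldehyde
Conditions: PPh3, DIAD (1.3 equiv each), toluene (1 M), 0 °C → rt, ultrasound
Reagents that add atoms: none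
Why: Mitsunobu etherification; the acidic phenol displaces the oxyphosphonium of 7 by SN2 with inversion, turning the (R)-carbinol into the (S)-benzylic aryl ether that is C2 of the flavan, while the primary chloride is inert.

Step 5
Reactants: 8 2-[(1S)-3-chloro-1-phenylpropoxy]-3-iodo-4,6-dimethoxybenzaldehyde
Product: 9 2-[(1S)-3-chloro-1-phenylpropoxy]-1-ethynyl-3-iodo-4,6-dimethoxybenzene
Conditions: MeC(O)C(N2)P(O)(OMe)2 (1.3 equiv), K2CO3 (2 equiv), MeOH/THF, 0 °C → rt
Reagents that add atoms: dimethyl (1-diazo-2-oxopropyl)phosphonate, COP(=O)(OC)C(=[N+]=[N-])C(C)=O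
Why: Seyferth–Gilbert homologation in the Ohira–Bestmann version turns the non-enolisable aldehyde into the terminal alkyne under conditions mild enough to leave the aryl iodide, alkyl chloride and benzylic ether (with its stereocentre) untouched.

Step 6
Reactants: 9 2-[(1S)-3-chloro-1-phenylpropoxy]-1-ethynyl-3-iodo-4,6-dimethoxybenzene, 4 2-iodo-3,5-dimethoxy-4-methylphenol
Product: 13 2-[(2S)-5,7-dimethoxy-2-phenyl-3,4-dihydro-2H-chromen-8-yl]-4,6-dimethoxy-5-methyl-1-benzofuran, via dilithiated aryl ether 10 (not isolated), via 8-ethynylflavan 11 (not isolated), via alkynylphenol 12 (not isolated)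
Conditions: t-BuLi (3.1 equiv), THF, −78 °C → rt, 2 h; then 4 (1.05 equiv), Pd(PPh3)4 (5 mol %), CuI (5 mol %), Et3N, 65 °C, same flask
Reagents that add atoms: tert-butyllithium, [Li]C(C)(C)C (lithium of 10 only; no atom of it stays in 13)
Why: Proposed new method: three equivalents of t-BuLi turn 9 into the acetylide/aryllithium 10 (deprotonation plus iodine–lithium exchange, the third equivalent destroying t-BuI), the aryllithium closes ring C by 6-exo-tet SN2 on the primary chloride without touching the C2–O bond so the (S)-centre is kept, and the surviving acetylide is quenched not by water but by iodophenol 4, giving alkyne 11 and the lithium phenoxide, which couple under Pd/Cu catalysis to 12 and close the furan ring by 5-endo-dig O-attack; the closest known reactions are the Parham cyclisation of o-lithioaryl 3-halopropyl ethers to chromans and the Sonogashira (Castro–Stephens type) heteroannulation of o-iodophenols to 2-arylbenzofurans, and only their union in one flask is new.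

Step 7
Reactants: 13 2-[(2S)-5,7-dimethoxy-2-phenyl-3,4-dihydro-2H-chromen-8-yl]-4,6-dimethoxy-5-methyl-1-benzofuran
Product: 15 2-{2-[(2S)-5,7-dimethoxy-2-phenyl-3,4-dihydro-2H-chromen-8-yl]ethyl}-3,5-dimethoxy-4-methylphenol, via 2,3-dihydrobenzofuran 14 (not isolated)
Conditions: Et3SiH (6 equiv), CF3CO2H/CH2Cl2 1:1, 0 °C → rt
Reagents that add atoms: none
Why: Ionic hydrogenation (Kursanov–Parnes) first reduces the electron-rich furan C=C to 14, whose O–CH(aryl) bond is a 2,4,6-trialkoxybenzyl aryl ether that ionises in CF3CO2H and takes a second hydride to free the phenol and the CH2CH2 bridge, while the flavan C2–O bond, supported only by an unsubstituted phenyl, does not ionise and so the (S)-centre is kept.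

## Compound list
1 | 2,6-dimethoxytoluene | COc1cccc(OC)c1C | starting material
2 | 2-(3,5-dimethoxy-4-methylphenyl)-4,4,5,5-tetramethyl-1,3,2-dioxaborolane | COc1cc(cc(OC)c1C)B1OC(C)(C)C(C)(C)O1 | intermediate
3 | 3,5-dimethoxy-4-methylphenol | COc1cc(O)cc(OC)c1C | intermediate
4 | 2-iodo-3,5-dimethoxy-4-methylphenol | COc1cc(O)c(I)c(OC)c1C | intermediate
5 | 2-hydroxy-4,6-dimethoxybenzaldehyde | COc1cc(O)c(C=O)c(OC)c1 | starting material
6 | 2-hydroxy-3-iodo-4,6-dimethoxybenzaldehyde | COc1cc(OC)c(C=O)c(O)c1I | intermediate
7 | (1R)-3-chloro-1-phenylpropan-1-ol | O[C@H](CCCl)c1ccccc1 | starting material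
8 | 2-[(1S)-3-chloro-1-phenylpropoxy]-3-iodo-4,6-dimethoxybenzaldehyde | COc1cc(OC)c(C=O)c(O[C@@H](CCCl)c2ccccc2)c1I | intermediate
9 | 2-[(1S)-3-chloro-1-phenylpropoxy]-1-ethynyl-3-iodo-4,6-dimethoxybenzene | COc1cc(OC)c(C#C)c(O[C@@H](CCCl)c2ccccc2)c1I | intermediate
10 | dilithio derivative of 9 (lithium acetylide, aryllithium in place of iodine), (S) | COc1cc(OC)c(C#C[Li])c(O[C@@H](CCCl)c2ccccc2)c1[Li] | intermediate
11 | (2S)-8-ethynyl-5,7-dimethoxy-2-phenyl-3,4-dihydro-2H-chromene (formed as its lithium acetylide, protonated by 4) | C#Cc1c(OC)cc(OC)c2c1O[C@H](c1ccccc1)CC2 | intermediate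
12 | 2-{[(2S)-5,7-dimethoxy-2-phenyl-3,4-dihydro-2H-chromen-8-yl]ethynyl}-3,5-dimethoxy-4-methylphenol | COc1cc(O)c(C#Cc2c(OC)cc(OC)c3c2O[C@H](c2ccccc2)CC3)c(OC)c1C | intermediate
13 | 2-[(2S)-5,7-dimethoxy-2-phenyl-3,4-dihydro-2H-chromen-8-yl]-4,6-dimethoxy-5-methyl-1-benzofuran | COc1cc2oc(-c3c(OC)cc(OC)c4c3O[C@H](c3ccccc3)CC4)cc2c(OC)c1C | intermediate
14 | 2-[(2S)-5,7-dimethoxy-2-phenyl-3,4-dihydro-2H-chromen-8-yl]-4,6-dimethoxy-5-methyl-2,3-dihydro-1-benzofuran (both epimers at the new furan carbon) | COc1cc2OC(Cc2c(OC)c1C)c1c(OC)cc(OC)c2c1O[C@H](c1ccccc1)CC2 | intermediate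
15 | 2-{2-[(2S)-5,7-dimethoxy-2-phenyl-3,4-dihydro-2H-chromen-8-yl]ethyl}-3,5-dimethoxy-4-methylphenol | COc1cc(O)c(CCc2c(OC)cc(OC)c3c2O[C@H](c2ccccc2)CC3)c(OC)c1C | target

## Step count
- Total step count: 7.
- Longest linear sequence: 5 steps (5 → 6 → 8 → 9 → 13 → 15).

## Steps most likely to fail

**Step 6.**
- Risks: the aryllithium may pull the benzylic C2–H (Wittig-type rearrangement, loss of ee). It may displace the chloride too slowly. The lithium salts may slow the palladium cycle.
- Fallback: it sets out from 9 and closes ring C under neutral reductive conditions instead of with an organolithium. This is a nickel-catalysed intramolecular cross-electrophile coupling (NiBr2(dme), 4,4'-di-tert-butyl-2,2'-bipyridine, Zn, NaI, DMA, 60 °C). It gives 11, which is now isolated.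
- In a separate flask 11 and 4 are joined by the Pd(PPh3)4/CuI/Et3N heteroannulation, and the route is rejoined at 13. This fallback makes no new compound (F0).

**Step 4.**
- Risks: phenol 6 carries two ortho substituents, so the intermolecular SN2 on a secondary benzylic centre may be slow. Elimination or partial SN1 erosion of ee could then compete.
- Fallback: it sets out from 6 and 7 and reverses the order of bond formation. A nickel-catalysed cross-electrophile coupling of the aryl iodide with the primary chloride (NiBr2(dme), bipyridine ligand, Zn, NaI, DMA) makes the C4–C4a bond first and leaves the carbinol untouched. The product is 2-hydroxy-3-[(3R)-3-hydroxy-3-phenylpropyl]-4,6-dimethoxybenzaldehyde F1.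
- An intramolecular, and therefore unhindered, Mitsunobu closure (PPh3, DIAD, THF) then inverts the carbinol. This gives (2S)-5,7-dimethoxy-2-phenyl-3,4-dihydro-2H-chromene-8-carbaldehyde F2.
- Ohira–Bestmann homologation of the aldehyde brings the route back at 11.

**Step 7.**
- Risks: the reduction may stop at 14. Alternatively, the acid may begin to open or racemise ring C before the furan is consumed.
- Fallback: it avoids the benzofuran altogether and sets out from 11 (obtained by quenching the first stage of step 6 with water) and 4.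
- Phenol 4 is benzylated (BnBr, K2CO3, acetone) to 1-(benzyloxy)-2-iodo-3,5-dimethoxy-4-methylbenzene F3.
- Sonogashira coupling of this iodide with 11 cannot cyclise. It gives (2S)-8-{[6-(benzyloxy)-2,4-dimethoxy-3-methylphenyl]ethynyl}-5,7-dimethoxy-2-phenyl-3,4-dihydro-2H-chromene F4.
- One neutral hydrogenation (H2, Pd/C, EtOAc, stopped after uptake) saturates the alkyne and removes the benzyl group. The route is rejoined at 15.

Further compounds
F0 | step 6 | none | none
F1 | step 4 | 2-hydroxy-3-[(3R)-3-hydroxy-3-phenylpropyl]-4,6-dimethoxybenzaldehyde | COc1cc(OC)c(C=O)c(O)c1CC[C@@H](O)c1ccccc1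
F2 | step 4 | (2S)-5,7-dimethoxy-2-phenyl-3,4-dihydro-2H-chromene-8-carbaldehyde | O=Cc1c(OC)cc(OC)c2c1O[C@H](c1ccccc1)CC2
F3 | step 7 | 1-(benzyloxy)-2-iodo-3,5-dimethoxy-4-methylbenzene | COc1cc(OCc2ccccc2)c(I)c(OC)c1C
F4 | step 7 | (2S)-8-{[6-(benzyloxy)-2,4-dimethoxy-3-methylphenyl]ethynyl}-5,7-dimethoxy-2-phenyl-3,4-dihydro-2H-chromene | COc1cc(OCc2ccccc2)c(C#Cc2c(OC)cc(OC)c3c2O[C@H](c2ccccc2)CC3)c(OC)c1C
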